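**Plan**

1. Ring C is opened at O1–C2 and at C3–C4, which leads back to a ring A benzaldehyde (C4 as CHO on C4a, C8a–O masked) and a ring B arylacetylene.
2. Ring A is cut at C5–C6 and C4a–C8a. C6, C7, C8 and C8a carry four oxygens in a row and are the four ring carbons of dimethyl squarate; C5 (OMe) and C4a (bearing C4) are the two carbons of a 2-methoxyvinyl unit. This match is what lets ring A be made by a cyclobutenone ring expansion.
3. Forward: vinyl bromide, then vinyllithium plus squarate (C4a–C8a), thermal ring expansion to ring A (C5–C6), aldehyde release, acetylide addition (C3–C4) and oxidation, O1–C2 closure to ring C, hydrogenolysis.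
4. Rings arise in the order A (step 3), then C (step 10); ring B is bought as 2-hydroxy-6-methoxybenzaldehyde.
5. The target has no stereocentre. The stereochemical demands are the Z geometry of the vinyl bromide (lithium cis to methoxy) and outward rotation of the carbinol oxygen in the ring opening; the racemic centres of 7, 9 and 17 are erased by aromatisation or oxidation.
6. The carbinol oxygen is capped as a MOM ether, so the ring expansion delivers C6–OH free and C8a–O protected, i.e. the two hydroquinone oxygens already differentiated.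

Key step: step 3

Assumption: 1,3,3-trimethoxypropene is used as the E/Z mixture supplied, and the dehydrobromination of step 1 is taken to favour the Z bromide; the geometry is to be checked by NOE (vinyl H to acetal H) before step 2.

**Step 1**
Reactants: 1 1,3,3-trimethoxyprop-1-ene
Product: 3 (1Z)-2-bromo-1,3,3-trimethoxyprop-1-ene, via dibromide 2 (not isolated)
Conditions: Br2 (1.0 equiv), CH2Cl2, −78 °C; then Et3N (2.5 equiv), −78 °C → rt; distillation
Reagents that add atoms: bromine, BrBr
Why: Bromination–dehydrobromination of an enol ether: Br2 adds across the electron-rich C1=C2 bond to give the α-bromo ether 2, and the amine then removes HBr through the bromo-oxocarbenium ion, which should place bromine on C2 and favour the Z alkene (Br cis to OMe, the bulky dimethoxymethyl group trans to it), the outcome known for the same sequence on methyl 3-methoxyacrylate.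

**Step 2**
Reactants: 3 (1Z)-2-bromo-1,3,3-trimethoxyprop-1-ene; 4 dimethyl squarate (3,4-dimethoxycyclobut-3-ene-1,2-dione)
Product: 7 2,3-dimethoxy-4-(methoxymethoxy)-4-[(1E)-1,3,3-trimethoxyprop-1-en-2-yl]cyclobut-2-en-1-one (racemic), via vinyllithium 5 (not isolated), via lithium alkoxide 6 (not isolated)
Conditions: 3 (1.1 equiv), t-BuLi (2.2 equiv), THF, −78 °C; cannulate into 4, THF, −78 °C; then MOMCl (3 equiv), −78 → 0 °C; Et3N-washed silica
Reagents that add atoms: chloromethyl methyl ether, COCCl
Why: Bromine–lithium exchange proceeds with retention to a vinyllithium whose lithium is cis to the β-methoxy group, so anti-periplanar β-elimination of LiOMe is not available at −78 °C; 1,2-addition of vinyllithiums to one of the two equivalent carbonyl groups of a squarate ester is standard, and the tertiary lithium alkoxide is O-alkylated in the flask by the reactive α-chloro ether (Williamson-type trapping), the new stereocentre being formed as a racemate that is destroyed in step 3.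

**Step 3**
Reactants: 7 2,3-dimethoxy-4-(methoxymethoxy)-4-[(1E)-1,3,3-trimethoxyprop-1-en-2-yl]cyclobut-2-en-1-one
Product: 10 3-(dimethoxymethyl)-2,5,6-trimethoxy-4-(methoxymethoxy)phenol, via dienylketene 8 (not isolated), via cyclohexadienone 9 (not isolated)
Conditions: degassed toluene (0.02 M), 110 °C, argon
Reagents that add atoms: none
Why: Moore ring expansion: thermal conrotatory 4π opening of the C1–C4 bond of the cyclobutenone gives dienylketene 8, disrotatory 6π electrocyclisation then joins the ketene carbon (future C6) to the methoxy-bearing alkene terminus (future C5), and dienone 9 enolises through its only ring hydrogen, C5–H, to phenol 10. The closest known reaction type is the thermolysis of 4-alkenyl-4-hydroxy- or 4-alkoxycyclobutenones made from squarate esters, which gives hydroquinones or their monoethers at 80–140 °C. Ring A, the one ring formed, is closed by the 6π electrocyclisation (C5–C6 bond), and aromatisation makes the closure irreversible. No stereocentre survives: the sp3 centre at C5 in 9 is lost on tautomerisation and the carbinol centre of 7 becomes aromatic C8a. The step needs torquoselectivity (alkenyl inward, oxygen outward), which the donor OMOM group on C4 secures by its strong outward preference; because C5 carries only H and OMe, the methoxy group cannot be lost on aromatisation. The ketene carbonyl emerges as the free C6–OH and the MOM-bearing carbinol oxygen as C8a–O, so the two hydroquinone oxygens leave the step differentiated.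

**Step 4**
Reactants: 10 3-(dimethoxymethyl)-2,5,6-trimethoxy-4-(methoxymethoxy)phenol
Product: 11 1-(benzyloxy)-3-(dimethoxymethyl)-2,5,6-trimethoxy-4-(methoxymethoxy)benzene
Conditions: BnBr, K2CO3, Bu4NI (cat.), DMF, rt
Reagents that add atoms: benzyl bromide, BrCc1ccccc1
Why: Williamson etherification: the C6 phenol is the only acidic site and its potassium phenoxide is benzylated in DMF while the acetal and the MOM ether are inert to base.

**Step 5**
Reactants: 11 1-(benzyloxy)-3-(dimethoxymethyl)-2,5,6-trimethoxy-4-(methoxymethoxy)benzene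
Product: 12 3-(benzyloxy)-2,4,5-trimethoxy-6-(methoxymethoxy)benzaldehyde
Conditions: PPTS (0.1 equiv), acetone/H2O (10:1), rt
Reagents that add atoms: water, O
Why: Acid-catalysed acetal hydrolysis: under pyridinium tosylate in wet acetone the benzylic dimethyl acetal ionises to an aryl-stabilised oxocarbenium ion and is hydrolysed far faster than the aryl MOM ether or the benzyl ether can react, releasing the C4 aldehyde.

**Step 6**
Reactants: 13 2-hydroxy-6-methoxybenzaldehyde
Product: 14 2-(benzyloxy)-6-methoxybenzaldehyde
Conditions: BnBr, K2CO3, DMF, 60 °C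
Reagents that add atoms: benzyl bromide, BrCc1ccccc1
Why: Williamson etherification of the chelated phenol with benzyl bromide, routine for salicylaldehydes in warm DMF.

**Step 7**
Reactants: 14 2-(benzyloxy)-6-methoxybenzaldehyde
Product: 15 1-(benzyloxy)-2-ethynyl-3-methoxybenzene
Conditions: dimethyl (1-diazo-2-oxopropyl)phosphonate, K2CO3, MeOH, 0 °C → rt
Reagents that add atoms: dimethyl (1-diazo-2-oxopropyl)phosphonate, CC(=O)C(=[N+]=[N-])P(=O)(OC)OC
Why: Seyferth–Gilbert homologation with the Ohira–Bestmann reagent: methanolysis of the acetyl group gives the diazomethylphosphonate anion, which adds to the non-enolisable aldehyde, and after loss of dimethyl phosphate and N2 the alkylidene carbene rearranges by 1,2-hydrogen shift to the terminal alkyne.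

**Step 8**
Reactants: 15 1-(benzyloxy)-2-ethynyl-3-methoxybenzene; 12 3-(benzyloxy)-2,4,5-trimethoxy-6-(methoxymethoxy)benzaldehyde
Product: 17 1-[3-(benzyloxy)-2,4,5-trimethoxy-6-(methoxymethoxy)phenyl]-3-[2-(benzyloxy)-6-methoxyphenyl]prop-2-yn-1-ol (racemic), via lithium acetylide 16 (not isolated)
Conditions: 15 (1.3 equiv), n-BuLi (1.25 equiv), THF, −78 °C; then 12, −78 → 0 °C; aq. NH4Cl
Reagents that add atoms: none
Why: 1,2-Addition of a lithium acetylide to a non-enolisable aromatic aldehyde, helped by chelation of lithium between the aldehyde and the ortho MOM oxygen; the carbinol stereocentre is formed as a racemate and is removed by the oxidation in step 9.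

**Step 9**
Reactants: 17 1-[3-(benzyloxy)-2,4,5-trimethoxy-6-(methoxymethoxy)phenyl]-3-[2-(benzyloxy)-6-methoxyphenyl]prop-2-yn-1-ol
Product: 18 1-[3-(benzyloxy)-2,4,5-trimethoxy-6-(methoxymethoxy)phenyl]-3-[2-(benzyloxy)-6-methoxyphenyl]prop-2-yn-1-one
Conditions: activated MnO2 (excess), CH2Cl2, rt
Reagents that add atoms: none
Why: MnO2 oxidises benzylic–propargylic alcohols selectively to ynones under neutral conditions, and with both phenolic oxygens of ring A etherified no quinone formation can compete.

**Step 10**
Reactants: 18 1-[3-(benzyloxy)-2,4,5-trimethoxy-6-(methoxymethoxy)phenyl]-3-[2-(benzyloxy)-6-methoxyphenyl]prop-2-yn-1-one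
Product: 21 6-(benzyloxy)-2-[2-(benzyloxy)-6-methoxyphenyl]-5,7,8-trimethoxy-4H-chromen-4-one, via enaminone 19 (not isolated), via phenolic enaminone 20 (not isolated)
Conditions: Et2NH (3 equiv), EtOH, rt; then 3 M aq. HCl, 60 °C
Reagents that add atoms: none
Why: Aza-Michael addition of the secondary amine turns the ynone into a β-amino enone whose only electrophilic carbon is the future C2, and aqueous acid then cleaves the aryl MOM ether so that the freed C8a–OH adds to the protonated enaminone and expels diethylamine (addition–elimination, the usual closure of ortho-hydroxyaryl enaminones to chromones), which allows only the six-membered pyranone and not the five-membered aurone; any enaminone hydrolysed to the 1,3-diketone converges on the same flavone by acid cyclodehydration.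

**Step 11**
Reactants: 21 6-(benzyloxy)-2-[2-(benzyloxy)-6-methoxyphenyl]-5,7,8-trimethoxy-4H-chromen-4-one
Product: 22 6,2'-dihydroxy-5,7,8,6'-tetramethoxyflavone
Conditions: H2 (1 atm), Pd/C (10% palladium on carbon), EtOAc/MeOH, rt
Reagents that add atoms: none
Why: Catalytic hydrogenolysis cleaves both aryl benzyl ethers at 1 atm and room temperature, conditions under which the flavone C2=C3 bond (a vinylogous ester) and the aryl methyl ethers are left untouched.

**Compound list**

1 | 1,3,3-trimethoxyprop-1-ene (E/Z mixture as supplied) | COC=CC(OC)OC | starting material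
2 | 1,2-dibromo-1,3,3-trimethoxypropane (diastereomer mixture) | COC(Br)C(Br)C(OC)OC | intermediate
3 | (1Z)-2-bromo-1,3,3-trimethoxyprop-1-ene | CO/C=C(\Br)C(OC)OC | intermediate
4 | dimethyl squarate (3,4-dimethoxycyclobut-3-ene-1,2-dione) | COC1=C(OC)C(=O)C1=O | starting material
5 | [(1E)-1,3,3-trimethoxyprop-1-en-2-yl]lithium (Li cis to OMe) | CO/C=C(\[Li])C(OC)OC | intermediate
6 | lithium 2,3-dimethoxy-4-oxo-1-[(1E)-1,3,3-trimethoxyprop-1-en-2-yl]cyclobut-2-en-1-olate (racemic) | COC1=C(OC)C([O-])(C1=O)/C(=C\OC)C(OC)OC.[Li+] | intermediate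
7 | 2,3-dimethoxy-4-(methoxymethoxy)-4-[(1E)-1,3,3-trimethoxyprop-1-en-2-yl]cyclobut-2-en-1-one (racemic) | COC1=C(OC)C(OCOC)(C1=O)/C(=C\OC)C(OC)OC | intermediate
8 | dienylketene: 5-(dimethoxymethyl)-2,3,6-trimethoxy-4-(methoxymethoxy)hexa-1,3,5-trien-1-one, C2 and the methoxyvinyl unit cis across C3=C4 | O=C=C(OC)/C(OC)=C(OCOC)\C(=C/OC)C(OC)OC | intermediate
9 | 5-(dimethoxymethyl)-2,3,6-trimethoxy-4-(methoxymethoxy)cyclohexa-2,4-dien-1-one (racemic) | COC1C(=O)C(OC)=C(OC)C(OCOC)=C1C(OC)OC | intermediate
10 | 3-(dimethoxymethyl)-2,5,6-trimethoxy-4-(methoxymethoxy)phenol | COCOc1c(OC)c(OC)c(O)c(OC)c1C(OC)OC | intermediate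
11 | 1-(benzyloxy)-3-(dimethoxymethyl)-2,5,6-trimethoxy-4-(methoxymethoxy)benzene | COCOc1c(OC)c(OC)c(OCc2ccccc2)c(OC)c1C(OC)OC | intermediate
12 | 3-(benzyloxy)-2,4,5-trimethoxy-6-(methoxymethoxy)benzaldehyde | COCOc1c(OC)c(OC)c(OCc2ccccc2)c(OC)c1C=O | intermediate
13 | 2-hydroxy-6-methoxybenzaldehyde | COc1cccc(O)c1C=O | starting material
14 | 2-(benzyloxy)-6-methoxybenzaldehyde | COc1cccc(OCc2ccccc2)c1C=O | intermediate
15 | 1-(benzyloxy)-2-ethynyl-3-methoxybenzene | COc1cccc(OCc2ccccc2)c1C#C | intermediate
16 | {[2-(benzyloxy)-6-methoxyphenyl]ethynyl}lithium | COc1cccc(OCc2ccccc2)c1C#C[Li] | intermediate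
17 | 1-[3-(benzyloxy)-2,4,5-trimethoxy-6-(methoxymethoxy)phenyl]-3-[2-(benzyloxy)-6-methoxyphenyl]prop-2-yn-1-ol (racemic) | COCOc1c(OC)c(OC)c(OCc2ccccc2)c(OC)c1C(O)C#Cc1c(OC)cccc1OCc1ccccc1 | intermediate
18 | 1-[3-(benzyloxy)-2,4,5-trimethoxy-6-(methoxymethoxy)phenyl]-3-[2-(benzyloxy)-6-methoxyphenyl]prop-2-yn-1-one | COCOc1c(OC)c(OC)c(OCc2ccccc2)c(OC)c1C(=O)C#Cc1c(OC)cccc1OCc1ccccc1 | intermediate
19 | 1-[3-(benzyloxy)-2,4,5-trimethoxy-6-(methoxymethoxy)phenyl]-3-[2-(benzyloxy)-6-methoxyphenyl]-3-(diethylamino)prop-2-en-1-one (alkene geometry not defined) | CCN(CC)C(=CC(=O)c1c(OCOC)c(OC)c(OC)c(OCc2ccccc2)c1OC)c1c(OC)cccc1OCc1ccccc1 | intermediate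
20 | 1-[3-(benzyloxy)-6-hydroxy-2,4,5-trimethoxyphenyl]-3-[2-(benzyloxy)-6-methoxyphenyl]-3-(diethylamino)prop-2-en-1-one (alkene geometry not defined) | CCN(CC)C(=CC(=O)c1c(O)c(OC)c(OC)c(OCc2ccccc2)c1OC)c1c(OC)cccc1OCc1ccccc1 | intermediate
21 | 6-(benzyloxy)-2-[2-(benzyloxy)-6-methoxyphenyl]-5,7,8-trimethoxy-4H-chromen-4-one | COc1cccc(OCc2ccccc2)c1-c1cc(=O)c2c(OC)c(OCc3ccccc3)c(OC)c(OC)c2o1 | intermediate
22 | 6,2'-dihydroxy-5,7,8,6'-tetramethoxyflavone | COc1cccc(O)c1-c1cc(=O)c2c(OC)c(O)c(OC)c(OC)c2o1 | target

**Step count**

Total: 11 steps. Longest linear sequence: 9 steps (1, 2, 3, 4, 5, 8, 9, 10, 11); steps 6 and 7 make the ring B alkyne.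

**Steps most likely to fail**

Step 2. The hindered tertiary lithium alkoxide 6 may be alkylated too slowly by MOMCl at low temperature, so that on warming it opens the four-membered ring prematurely or is merely protonated on work-up. The fallback sets out from 3 and 4 and returns at 7. The adduct is quenched at −78 °C with aqueous NH4Cl and isolated as 4-hydroxy-2,3-dimethoxy-4-[(1E)-1,3,3-trimethoxyprop-1-en-2-yl]cyclobut-2-en-1-one F1. The neutral carbinol is then etherified in a separate operation with MOMCl, iPr2NEt and catalytic Bu4NI in CH2Cl2, the usual way of capping 4-hydroxycyclobutenones as alkoxymethyl ethers, to give 7.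

Step 3. Ring opening of the fully etherified substrate may be slower than thermal decay of the acid-labile vinylogous acetal, or dienone 9 may fail to find a clean proton-transfer path to the phenol in the aprotic medium, so that the ketene is diverted to dimers. The fallback sets out from 3 and 4, through the carbinol F1 described above, and returns at 12. The ring expansion is moved to the hydroxy series, the most thoroughly documented form of this reaction. Heating F1 in degassed toluene at 110 °C should give 2-(dimethoxymethyl)-3,5,6-trimethoxybenzene-1,4-diol F2. Dilute HCl in THF added to the same flask should hydrolyse the acetal to the chelated, less oxidation-prone 2,5-dihydroxy-3,4,6-trimethoxybenzaldehyde F3. Its dianion (NaH, 2 equiv, DMF) is then treated with one equivalent of BnBr; the non-conjugated phenoxide meta to the formyl group is the more nucleophilic, which should give 3-(benzyloxy)-6-hydroxy-2,4,5-trimethoxybenzaldehyde F4. MOMCl and iPr2NEt then cap the chelated hydroxyl to give 12.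

Step 1. The amine hydrobromide formed during dehydrobromination may ionise the vinylogous acetal, or the α-bromo ether may form an ammonium salt and not eliminate, leaving little vinyl bromide or poor control of alkene geometry. The fallback sets out from 1 and returns at 3. Bromo-methoxylation of 1 with NBS in methanol at 0 °C should give the symmetrical, distillable 2-bromo-1,1,3,3-tetramethoxypropane F5. One molecule of methanol is then removed with TMSOTf and iPr2NEt in CH2Cl2 at −20 °C (acetal to enol ether through the silyl-activated oxocarbenium ion); the substrate has only one eliminable hydrogen, so the reaction must stop at 3, and no HBr is involved.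

**Further compounds**

F1 | step 2 | 4-hydroxy-2,3-dimethoxy-4-[(1E)-1,3,3-trimethoxyprop-1-en-2-yl]cyclobut-2-en-1-one (racemic) | COC1=C(OC)C(O)(C1=O)/C(=C\OC)C(OC)OC
F2 | step 3 | 2-(dimethoxymethyl)-3,5,6-trimethoxybenzene-1,4-diol | COc1c(O)c(OC)c(OC)c(O)c1C(OC)OC
F3 | step 3 | 2,5-dihydroxy-3,4,6-trimethoxybenzaldehyde | COc1c(O)c(OC)c(OC)c(O)c1C=O
F4 | step 3 | 3-(benzyloxy)-6-hydroxy-2,4,5-trimethoxybenzaldehyde | COc1c(OCc2ccccc2)c(OC)c(OC)c(O)c1C=O
F5 | step 1 | 2-bromo-1,1,3,3-tetramethoxypropane | COC(OC)C(Br)C(OC)OC
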